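The readings were generated by integration for an exercise; scatter was added.

4 questions stand on one flask, and I meet them with one ratio, read from the runs.

in all of them: substrate 0.050 M
- Saturday's: reagent 0.20 M; temperature 110 °C; the very flask that is asked about, followed so far
- Wednesday's: reagent 0.10 M; temperature 116 °C; run made earlier
- flask: reagent 0.200 M; temperature 110 °C; time 5.0 d

Saturday's run (percent of the substrate charged)

| time / d | product / % | substrate / % |
|---|---|---|
| 0.333 | 16.1 | 46.4 |
| 1.04 | 30.0 | 11.5 |
| 1.67 | 32.9 | 4.1 |
| 2.50 | 34.4 | 3.2 |
| 4.00 | 35.7 | 0.8 |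
| 5.00 | 36.7 | 1.4 |

Wednesday's run (percent of the substrate charged)

| time / h | product / % | substrate / % |
|---|---|---|
| 8.00 | 25.2 | 28.6 |
| 15.0 | 31.7 | 10.3 |
| 25.0 | 34.9 | 3.1 |
| 30.0 | 34.7 | 2.7 |
| 40.0 | 35.5 | 2.1 |
| 50.0 | 37.8 | 1.1 |

(standard deviation of a reading: 0.5 percentage points)

- north-east: at 5.0 d raise the temperature by 10 K, then wait 2.5 d
- south-east: change nothing and wait 2.5 d more
- north-west: at 5.0 d add reagent, 50.0% of the amount charged, then wait 2.5 d
- west: at 5.0 d take out 90% of the product then present, then wait 2.5 d

- removed product is counted in
- the numbers in the tables scatter with a standard deviation of 0.5 percentage points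
- additions bring no volume worth counting
- a reading of substrate is of its free form alone

- product, in percent of the substrate first charged, at 5.0 d
- the remedy with the largest gain of product, or "none" below 2 percentage points (north-east / south-east / north-west / west / none)
- product present, with what was taken out counted in, in percent of the substrate first charged, after north-east
- product present, with what was taken out counted in, in percent of the substrate first charged, after west

**The share.** I take s, c(product) gained over c(substrate) lost, the selectivity, which I call the share, and I write 0.339 for Saturday's flask at 1.04 d. Wednesday's flask gives 0.353 at 15.0 h. The zero of my scale is an even split, 0.5, and Saturday's share lies below it.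

**Bench rule.** Substrate falls from 46.4% to 11.5% between the first two readings, a half-life of 0.351 d. The rule calls a flask finished after 5 half-lives, here 1.75 d, with product at s times the substrate lost: 33.4% at 5.00 d. But the reading there is 36.7%.

**The border.** From 2.50 d to 5.00 d, product gains 2.3 percentage points while substrate loses 1.8 points, a late share of 1.28, above 1. Wednesday's flask reads 1.45 over its last 25.0 h. Each reading scatters by 0.5 points, so these ratios are rough. Yet 61.9% of Saturday's charge is unseen, and I read that as a store feeding product.

**My reckoning.** I keep 36.7% for now. The further time, 2.5 d, equals the span I just read, so waiting brings about 2.3 points, above the margin. Saturday's product rises from reading to reading, and Wednesday's one fall, from 34.9% to 34.7%, lies within the scatter, so I book west as waiting, which puts west at 39.0%. For north-west I have no separate reading, since the two runs differ in reagent and temperature together. Wednesday's late gain runs 3.03 times faster, at 116 °C against 110 °C, though with 0.10 M reagent against 0.20 M. Applying that factor, north-east reaches 43.7%, and it is my choice.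

The forecast says 36.4% now, north-east as best, 41.5% after north-east and 38.4% after west, seeing “a hidden reservoir slowly releasing substrate”.

**The result.** The flask gives 36.9%, and north-east gains 6.5 points against 2.1 points for waiting, with 43.4% after north-east and 39.0% after west.

    substrate ⇌ intermediate A (K = 31.0, k = 1.53 × 10⁻⁵ s⁻¹, Ea = 122 kJ mol⁻¹, ΔH = −53.0 kJ mol⁻¹)
    substrate + reagent ⇌ intermediate B (K = 4.39 M⁻¹, k = 1.57 × 10⁻⁵ M⁻¹ s⁻¹, Ea = 85.0 kJ mol⁻¹, ΔH = −29.0 kJ mol⁻¹)
    substrate → product (k = 8.53 × 10⁻⁶ s⁻¹, Ea = 119 kJ mol⁻¹)
    intermediate A ⇌ intermediate C (K = 0.230, k = 4.12 × 10⁻⁶ s⁻¹, Ea = 124 kJ mol⁻¹, ΔH = −1.00 kJ mol⁻¹)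
    reagent + intermediate C ⇌ intermediate D (K = 7.50 M⁻¹, k = 1.45 × 10⁻⁴ M⁻¹ s⁻¹, Ea = 99.0 kJ mol⁻¹, ΔH = −18.0 kJ mol⁻¹)
    (constants at 110 °C)

**Same ratio.** In the flask at 5.00 d, the share is 0.374, above the early reading, with intermediate A holding 37.9% of the charge. A neighbouring flask kept at 135 °C, with amounts and time held, has 0.64% substrate left and 83.1% product. Its share is 0.836, past the even split, and intermediate A there holds 10.7%.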